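**Plan**

1. The target is an achiral bibenzyl. On its central ring the carbon bearing the ArCH2CH2 chain and the carbon bearing the 4-hydroxybenzyl CH2 are ortho neighbours. The chain CH2 bound to the 3-methoxyphenyl ring and the diarylmethane carbon can therefore be tied into a five-membered ring: the target is a ring-opened (1,2-seco) 1-arylindane.
2. Retrosynthesis: (i) diarylmethane CH2 back to C=O and both phenols back to benzyl ethers; (ii) cut the bond between the 3-methoxyphenyl ring carbon and its CH2 while re-joining that CH2 to the carbonyl carbon, giving 3-bromoanisole and a 1-aryl-indan-1-ol; (iii) cut the carbinol–aryl bond (aryl Grignard + indan-1-one); (iv) cut the two O–alkyl bonds and the acyl–arene bond of the indanone.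
3. Forward: the five-membered ring is closed first on a symmetric 3,5-dimethoxyphenyl ring (one isomer possible). The peri C=O then tells the two oxygens apart (free 5-OH benzylated, hydrogen-bonded 7-OH methylated). The 4-benzyloxyphenyl group is added to C1, the key step opens the ring between C1 and C2 and bonds C2 to the anisole ring, and one hydrogenation removes the helpers (carbonyl oxygen, two benzyl groups).
4. Stereochemistry: the target has no stereocentre; the only stereocentre of the route (C1 of the indanol, racemic) becomes the carbonyl carbon in the key step.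

Key step: step 6

Remark: the target is achiral, so no enantiomer has to be controlled; compound 7 is used as the racemate.

**Route**

Step 1
Reactants: 1 3-(3,5-dimethoxyphenyl)propanoic acid
Product: 2 5,7-dimethoxy-2,3-dihydro-1H-inden-1-one
Conditions: MeSO3H (solvent), 90 °C
Reagents that add atoms: none
Why: Intramolecular Friedel–Crafts acylation (cyclodehydration) of a 3-arylpropanoic acid should close the five-membered ring at the only kind of free ortho position of the symmetric ring (para to one OMe, ortho to the other), so a single indanone is expected.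

Step 2
Reactants: 2 5,7-dimethoxy-2,3-dihydro-1H-inden-1-one
Product: 3 5,7-dihydroxy-2,3-dihydro-1H-inden-1-one
Conditions: BBr3 (4 equiv), CH2Cl2, −78 °C → rt; then H2O
Reagents that add atoms: none
Why: Lewis-acid cleavage of both aryl methyl ethers with BBr3 (excess, because the ketone also binds boron) should give the dihydroxy ketone after hydrolysis of the aryl borates.

Step 3
Reactants: 3 5,7-dihydroxy-2,3-dihydro-1H-inden-1-one
Product: 4 5-(benzyloxy)-7-hydroxy-2,3-dihydro-1H-inden-1-one
Conditions: BnBr (1.05 equiv), K2CO3 (1.1 equiv), acetone, 50 °C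
Reagents that add atoms: benzyl bromide, BrCc1ccccc1
Why: Chemoselective Williamson etherification: the 5-OH (para to C=O, more acidic, not hydrogen-bonded) should be alkylated while the 7-OH is held by the peri carbonyl, as in the 4-O-alkylation of 2,4-dihydroxyaryl ketones.

Step 4
Reactants: 4 5-(benzyloxy)-7-hydroxy-2,3-dihydro-1H-inden-1-one
Product: 5 5-(benzyloxy)-7-methoxy-2,3-dihydro-1H-inden-1-one
Conditions: MeI (3 equiv), K2CO3, DMF, 50 °C
Reagents that add atoms: iodomethane, CI
Why: Williamson methylation of the remaining chelated phenol under more forcing conditions; K2CO3 is too weak to enolise the ketone, so C-methylation at C2 is not expected.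

Step 5
Reactants: 5 5-(benzyloxy)-7-methoxy-2,3-dihydro-1H-inden-1-one; 6 [4-(benzyloxy)phenyl]magnesium bromide (commercial THF solution)
Product: 7 rac-5-(benzyloxy)-1-[4-(benzyloxy)phenyl]-7-methoxy-2,3-dihydro-1H-inden-1-ol
Conditions: LaCl3·2LiCl (30 mol %), THF, 0 °C → rt; pH 7 phosphate buffer work-up; Et3N-deactivated silica
Reagents that add atoms: none
Why: 1,2-Addition of an aryl Grignard reagent to the ketone, with the lanthanum salt favouring addition over enolisation; the carbinol centre forms racemic and is destroyed in step 6, and the buffered work-up avoids dehydration to the indene.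

Step 6
Reactants: 7 rac-5-(benzyloxy)-1-[4-(benzyloxy)phenyl]-7-methoxy-2,3-dihydro-1H-inden-1-ol; 8 3-bromoanisole (2 equiv)
Product: 10 [4-(benzyloxy)phenyl]{4-(benzyloxy)-2-methoxy-6-[2-(3-methoxyphenyl)ethyl]phenyl}methanone, via ring-opened keto alkyl radical 9 (not isolated)
Conditions: [Mes-Acr-Me]ClO4 (5 mol %), NiBr2·glyme (10 mol %), dtbbpy (12 mol %), 2,4,6-collidine (2 equiv), degassed MeCN, blue LEDs (450 nm), rt
Reagents that add atoms: none
Why: The excited acridinium oxidises one of the electron-rich alkoxyarenes on C1 while collidine takes the O–H proton (proton-coupled electron transfer), giving the C1 alkoxy radical, which undergoes β-scission of the ring bond C1–C2 to the diaryl ketone and primary radical 9; 9 is captured by the aryl–nickel species formed from 8, and reductive elimination from Ni(III) forms the CH2–aryl bond. The closest known reaction type is the photoredox/nickel ring-opening arylation of 1-aryl-cycloalkanols with aryl bromides (PCET-enabled C–C cleavage with remote arylation). No ring is closed: the five-membered ring of the indanol is opened, and no stereocentre is formed, the racemic carbinol carbon becoming the carbonyl carbon. Scission must occur at C1–C2 and not at a C1–aryl bond, which is secured because only this scission gives an sp3 radical and a conjugated diaryl ketone. Cross-coupling of 9 must outrun hydrogen abstraction and re-addition to the ketone, which is helped by the hindered, twisted carbonyl, by excess 8 and by the absence of a hydrogen-atom donor. Oxidation must start at the carbinol, which is secured because the two most electron-rich rings (the 3,5-dialkoxy ring and the 4-benzyloxyphenyl ring) both sit on C1.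

Step 7
Reactants: 10 [4-(benzyloxy)phenyl]{4-(benzyloxy)-2-methoxy-6-[2-(3-methoxyphenyl)ethyl]phenyl}methanone
Product: 13 4-[(4-hydroxyphenyl)methyl]-3-methoxy-5-[2-(3-methoxyphenyl)ethyl]phenol, via debenzylated diaryl ketone 11 (not isolated), via benzhydrol 12 (not isolated)
Conditions: H2 (4 bar), 10% Pd/C, EtOH/AcOH 4:1, cat. H2SO4, 50 °C
Reagents that add atoms: none
Why: Heterogeneous hydrogenolysis should cleave both benzyl ethers, hydrogenate the diaryl ketone to the doubly benzylic, para-oxygen-activated benzhydrol and cleave its C–O bond under the acidic conditions (diaryl ketone to diarylmethane reduction over Pd/C), leaving the aryl methyl ethers untouched.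

**Compound list**

1 | 3-(3,5-dimethoxyphenyl)propanoic acid | COc1cc(CCC(=O)O)cc(OC)c1 | starting material
2 | 5,7-dimethoxy-2,3-dihydro-1H-inden-1-one | COc1cc(OC)c2C(=O)CCc2c1 | intermediate
3 | 5,7-dihydroxy-2,3-dihydro-1H-inden-1-one | Oc1cc(O)c2C(=O)CCc2c1 | intermediate
4 | 5-(benzyloxy)-7-hydroxy-2,3-dihydro-1H-inden-1-one | Oc1cc(OCc2ccccc2)cc2CCC(=O)c12 | intermediate
5 | 5-(benzyloxy)-7-methoxy-2,3-dihydro-1H-inden-1-one | COc1cc(OCc2ccccc2)cc2CCC(=O)c12 | intermediate
6 | [4-(benzyloxy)phenyl]magnesium bromide | Br[Mg]c1ccc(OCc2ccccc2)cc1 | starting material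
7 | rac-5-(benzyloxy)-1-[4-(benzyloxy)phenyl]-7-methoxy-2,3-dihydro-1H-inden-1-ol | COc1cc(OCc2ccccc2)cc2CCC(O)(c3ccc(OCc4ccccc4)cc3)c12 | intermediate
8 | 3-bromoanisole (1-bromo-3-methoxybenzene) | COc1cccc(Br)c1 | starting material
9 | 2-{5-(benzyloxy)-2-[4-(benzyloxy)benzoyl]-3-methoxyphenyl}ethyl radical | [CH2]Cc1cc(OCc2ccccc2)cc(OC)c1C(=O)c1ccc(OCc2ccccc2)cc1 | intermediate (not isolated)
10 | [4-(benzyloxy)phenyl]{4-(benzyloxy)-2-methoxy-6-[2-(3-methoxyphenyl)ethyl]phenyl}methanone | COc1cccc(CCc2cc(OCc3ccccc3)cc(OC)c2C(=O)c2ccc(OCc3ccccc3)cc2)c1 | intermediate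
11 | (4-hydroxyphenyl){4-hydroxy-2-methoxy-6-[2-(3-methoxyphenyl)ethyl]phenyl}methanone | COc1cccc(CCc2cc(O)cc(OC)c2C(=O)c2ccc(O)cc2)c1 | intermediate (not isolated)
12 | rac-4-[hydroxy(4-hydroxyphenyl)methyl]-3-methoxy-5-[2-(3-methoxyphenyl)ethyl]phenol | COc1cccc(CCc2cc(O)cc(OC)c2C(O)c2ccc(O)cc2)c1 | intermediate (not isolated)
13 | 4-[(4-hydroxyphenyl)methyl]-3-methoxy-5-[2-(3-methoxyphenyl)ethyl]phenol | COc1cccc(CCc2cc(O)cc(OC)c2Cc2ccc(O)cc2)c1 | target

**Step count and risks**

Total step count: 7. Longest linear sequence: 7 steps (1 → 13); partners 6 and 8 are commercial.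

Steps most likely to fail:

Step 6. After β-scission the primary radical may abstract hydrogen or add back to the carbonyl faster than nickel captures it, the electron-rich benzyl ethers may be oxidised unproductively, or the carbinol may lose water to the indene in the presence of the collidinium salt. The fallback sets out from 5 and comes back at 10, and makes the anisole–carbon bond by two-electron chemistry before the ring is opened. Pd-catalysed ketone α-arylation of 5 with 8 (Pd(OAc)2, P(t-Bu)3, NaOt-Bu, toluene, 70 °C) should give 5-(benzyloxy)-7-methoxy-2-(3-methoxyphenyl)-2,3-dihydro-1H-inden-1-one F1. Addition of 6 (LaCl3·2LiCl, THF, 0 °C) should give 5-(benzyloxy)-1-[4-(benzyloxy)phenyl]-7-methoxy-2-(3-methoxyphenyl)-2,3-dihydro-1H-inden-1-ol F2 as a diastereomer mixture of no consequence. Redox-neutral PCET ring-opening of F2 (Ir(III) photocatalyst, 2,4,6-collidine, cat. PhSH, CH2Cl2, blue LEDs) should then cleave C1–C2 to a stabilised secondary benzylic radical, which the thiol reduces to 10.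

Step 5. The basic Grignard reagent may enolise the electron-rich indanone instead of adding, and the tertiary bis-benzylic carbinol may lose water during work-up or chromatography. The fallback sets out from 5 and comes back at 7 without an organometallic addition to the ketone. Enol triflation (KHMDS, PhNTf2, THF, −78 °C) should give 6-(benzyloxy)-4-methoxy-1H-inden-3-yl trifluoromethanesulfonate F3. Suzuki–Miyaura coupling with [4-(benzyloxy)phenyl]boronic acid (Pd(PPh3)4, K3PO4, dioxane/H2O, 80 °C) should give 6-(benzyloxy)-3-[4-(benzyloxy)phenyl]-4-methoxy-1H-indene F4. Mukaiyama hydration of F4 (Mn(dpm)3 cat., PhSiH3, O2, i-PrOH, 0 °C → rt) should place OH at the more substituted benzylic carbon under neutral conditions and give 7.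

Step 7. Hydrogenation may stall at the hindered, electron-rich diaryl ketone once the benzyl ethers are gone, or the benzhydrol may self-condense through its quinone methide under acid. The fallback sets out from 10 and comes back at 13, and separates the two reductions. Ionic hydrogenation (Et3SiH, TFA, CH2Cl2, 0 °C → rt) should reduce the carbonyl through the stabilised diarylmethyl cation to 5-(benzyloxy)-2-[4-(benzyloxy)benzyl]-1-methoxy-3-[2-(3-methoxyphenyl)ethyl]benzene F5. Neutral hydrogenolysis of F5 (H2, Pd/C, EtOAc/EtOH, rt) should then give 13.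

**Further compounds**

F1 | step 6 | 5-(benzyloxy)-7-methoxy-2-(3-methoxyphenyl)-2,3-dihydro-1H-inden-1-one (racemic) | COc1cccc(C2Cc3cc(OCc4ccccc4)cc(OC)c3C2=O)c1
F2 | step 6 | 5-(benzyloxy)-1-[4-(benzyloxy)phenyl]-7-methoxy-2-(3-methoxyphenyl)-2,3-dihydro-1H-inden-1-ol (diastereomer mixture) | COc1cccc(C2Cc3cc(OCc4ccccc4)cc(OC)c3C2(O)c2ccc(OCc3ccccc3)cc2)c1
F3 | step 5 | 6-(benzyloxy)-4-methoxy-1H-inden-3-yl trifluoromethanesulfonate | COc1cc(OCc2ccccc2)cc2CC=C(OS(=O)(=O)C(F)(F)F)c12
F4 | step 5 | 6-(benzyloxy)-3-[4-(benzyloxy)phenyl]-4-methoxy-1H-indene | COc1cc(OCc2ccccc2)cc2CC=C(c3ccc(OCc4ccccc4)cc3)c12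
F5 | step 7 | 5-(benzyloxy)-2-[4-(benzyloxy)benzyl]-1-methoxy-3-[2-(3-methoxyphenyl)ethyl]benzene | COc1cccc(CCc2cc(OCc3ccccc3)cc(OC)c2Cc2ccc(OCc3ccccc3)cc2)c1
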